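**Retrosynthetic overview**

1. Atom labels: ring C1–C6 (C1 = CMe2, C2 carries the side chain C1''–C4'', C4=C5, C6 carries the polyene C7…C3'); open-chain end C1'–C2'.
2. C50 skeleton: two Wittig unions of the C10 dialdehyde 14, at C11=C12 with ring-end phosphonium salt 13 and at C11'=C12' with open-chain phosphonium salt 26, then ester reduction.
3. Ring end: the ring of (S)-α-ionone is cut at C4=C5 by ozonolysis, which turns its old C3–C4 into C1''–C2''. The only ring of the target is re-closed in step 3 by bridging C2 and the C5 ketone with a two-carbon vinylphosphonium unit (C2–C3 by radical addition, C4=C5 by Wittig).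
4. Enabling feature: in seco compound 3 the C5 methyl ketone and the C2 methylene (β to the C2'' aldehyde, so open to one-electron enamine activation) are 1,4-related across the quaternary C1. A C3–C4 unit therefore completes the six-membered ring C1–C6, and C6 is kept from the terpenoid.
5. Open-chain end: (R)-lavandulol, Markovnikov hydration (C1'–OH), oxidation to the C3' aldehyde, two C5 Horner–Wadsworth–Emmons extensions. Ring order: one ring only, formed in step 3.

Key step: step 3

Remark: (S)-α-ionone and (R)-lavandulol are taken as purchasable in enantioenriched form; where only the racemates are at hand, each is resolved beforehand by the known lipase-mediated acylation route.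

**Route**

Step 1
Reactants: 1 (S)-α-ionone
Product: 2 2-methyl-2-{(E)-2-[(1S)-2,6,6-trimethylcyclohex-2-en-1-yl]ethenyl}-1,3-dioxolane
Conditions: Me3SiOCH2CH2OSiMe3, Me3SiOTf (cat.), CH2Cl2, −78 to −20 °C; pyridine quench
Reagents that add atoms: 1,2-bis(trimethylsilyloxy)ethane, C[Si](C)(C)OCCO[Si](C)(C)C
Why: Noyori ketalisation masks the enone under aprotic, cold conditions that should not move the ring double bond, so that C6–H is not vinylogously acidified once C5 becomes a ketone; no stereocenter is touched.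

Step 2
Reactants: 2 dioxolane
Product: 3 (5S)-4,4-dimethyl-5-[(E)-2-(2-methyl-1,3-dioxolan-2-yl)ethenyl]-6-oxoheptanal
Conditions: O3 (1.0 equiv, Sudan Red 7B as indicator), CH2Cl2, −78 °C; PPh3, −78 °C to rt
Reagents that add atoms: ozone, [O-][O+]=O
Why: Chemoselective ozonolysis, because the trisubstituted ring alkene C4=C5 should react far faster than the C7=C8 alkene, which is shielded by C6 and the dioxolane carbon and deactivated by two allylic oxygens; C6 is untouched.

Step 3
Reactants: 3 keto aldehyde, 4 (R)-2-(methoxydiphenylmethyl)pyrrolidine (auxiliary amine, recovered), 5 vinyltriphenylphosphonium bromide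
Product: 9 (3E)-4-[(1R,5R)-2,6,6-trimethyl-5-(2-oxoethyl)cyclohex-2-en-1-yl]but-3-en-2-one, via enamine 6 (not isolated), via ylide 7 (not isolated), via ring enamine 8 (not isolated)
Conditions: 4 (1.1 equiv), 5 (1.5 equiv), 4CzIPN (2 mol%), Cs2CO3 (2.5 equiv), 4 Å MS, MeCN, blue LEDs, 25 °C; then 1 M HCl, THF, rt
Reagents that add atoms: water, O
Why: Proposed new method: aldehyde 3 condenses with 4 to the (E)-enamine 6, whose photocatalytic one-electron oxidation and loss of a C2 proton give the 5π-electron β-enaminyl radical; this nucleophilic radical adds through C2 to the unsubstituted terminus of 5 (C2–C3), the α-phosphonio radical is reduced by the reduced photocatalyst to ylide 7 (radical-polar crossover), and 7 closes the ring by intramolecular Wittig olefination of the C5 methyl ketone (C4=C5). The closest known reactions are the photoredox-organocatalytic β-alkylation of saturated aldehydes with Michael acceptors, the radical/vinylphosphonium/carbonyl three-component olefination and the Schweizer vinylphosphonium annulation. The single ring closes in the 6-exo-trig mode (ylide carbon C4 onto the C5 carbonyl), which leaves the new alkene endocyclic. C2 is the only new stereocenter: in the planar (E)-configured radical the methoxydiphenylmethyl group of the (R)-amine should shield the Si face as in iminium-type conjugate additions, so that C3 enters on the Re face (2R), while C6 comes unchanged from 1. The step needs β- rather than α-reactivity of the enamine (one-electron pathway; the unsubstituted acceptor terminus suits the hindered radical), Wittig closure onto the ketone only (the aldehyde carbon stays masked as the enamine until the acidic work-up, which also removes the dioxolane) and integrity of C6–H (carbonate as the only base, room temperature).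

Step 4
Reactants: 9 keto aldehyde, 10 ethyl 2-(triphenyl-λ5-phosphanylidene)propanoate
Product: 11 ethyl (2E)-2-methyl-4-{(1R,5R)-4,6,6-trimethyl-5-[(1E)-3-oxobut-1-en-1-yl]cyclohex-3-en-1-yl}but-2-enoate
Conditions: 10 (1.3 equiv), CH2Cl2, rt
Reagents that add atoms: none
Why: Wittig olefination with a stabilised ylide should be selective for the aldehyde over the enone and give the (E)-trisubstituted enoate.

Step 5
Reactants: 11 enone ester
Product: 12 ethyl (2E)-4-{(1R,5R)-5-[(1E)-3-hydroxy-3-methylpenta-1,4-dien-1-yl]-4,6,6-trimethylcyclohex-3-en-1-yl}-2-methylbut-2-enoate (both carbinol epimers)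
Conditions: CH2=CHMgBr (1.2 equiv), THF, −78 °C; aq. NH4Cl
Reagents that add atoms: vinylmagnesium bromide, C=C[Mg]Br
Why: Grignard 1,2-addition to the methyl ketone should be much faster at −78 °C than attack on the hindered α-methyl enoate; the new carbinol center is formed unselectively and is lost in step 6.

Step 6
Reactants: 12 tertiary alcohol
Product: 13 {(2E,4E)-5-[(1R,5R)-5-[(2E)-4-ethoxy-3-methyl-4-oxobut-2-en-1-yl]-2,6,6-trimethylcyclohex-2-en-1-yl]-3-methylpenta-2,4-dien-1-yl}triphenylphosphonium bromide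
Conditions: PPh3·HBr (1.05 equiv), MeOH, rt
Reagents that add atoms: triphenylphosphine hydrobromide, [PH+](c1ccccc1)(c1ccccc1)c1ccccc1.[Br-]
Why: Acid-induced ionisation of the bis-allylic tertiary alcohol and capture of the pentadienyl cation at its terminus by PPh3 (the classical vinyl-ionol to phosphonium salt conversion) should give mainly the (E)-trisubstituted alkene.

Step 7
Reactants: 13 phosphonium bromide, 14 (2E,4E,6E)-2,7-dimethylocta-2,4,6-trienedial
Product: 15 ethyl (2E)-4-{(1R,5R)-5-[(1E,3E,5E,7E,9E,11E)-3,7,12-trimethyl-13-oxotrideca-1,3,5,7,9,11-hexaen-1-yl]-4,6,6-trimethylcyclohex-3-en-1-yl}-2-methylbut-2-enoate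
Conditions: 14 (3 equiv), NaOEt, EtOH/CH2Cl2, 0 °C to rt; then heptane, 90 °C, dark
Reagents that add atoms: none
Why: Wittig olefination of the semi-stabilised ylide with an excess of the symmetrical dialdehyde should give the mono-adduct, and thermal equilibration should convert the hindered (Z)-C11=C12 isomer into the all-(E) polyene.

Step 8
Reactants: 16 (R)-lavandulol
Product: 17 (2S)-2-(2-hydroxypropan-2-yl)-5-methylhex-4-en-1-ol
Conditions: Hg(OAc)2 (1.0 equiv), THF/H2O, rt; then NaBH4, aq. NaOH, 0 °C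
Reagents that add atoms: water, O
Why: Markovnikov oxymercuration–demercuration, in which the 1,1-disubstituted isopropenyl alkene should be mercurated much faster than the trisubstituted prenyl alkene (as in limonene to α-terpineol); the stereocenter is not involved and only its descriptor changes.

Step 9
Reactants: 17 diol
Product: 18 triethyl{[(2S)-5-methyl-2-{2-[(triethylsilyl)oxy]propan-2-yl}hex-4-en-1-yl]oxy}silane
Conditions: Et3SiOTf (2.5 equiv), 2,6-lutidine, CH2Cl2, −78 to 0 °C
Reagents that add atoms: triethylsilyl trifluoromethanesulfonate, CC[Si](CC)(CC)OS(=O)(=O)C(F)(F)F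
Why: Exhaustive silylation with the silyl triflate protects also the tertiary hydroxyl, which blocks retro-aldol cleavage of the later β-oxygenated aldehyde.

Step 10
Reactants: 18 bis(triethylsilyl) ether
Product: 19 (2R)-5-methyl-2-{2-[(triethylsilyl)oxy]propan-2-yl}hex-4-enal
Conditions: (COCl)2, DMSO, CH2Cl2, −78 to −40 °C; Et3N, −78 to 0 °C
Reagents that add atoms: none
Why: Swern conditions oxidise a primary triethylsilyl ether directly to the aldehyde, while the tertiary silyl ether should survive; the cold amine step should keep the α-stereocenter intact.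

Step 11
Reactants: 19 aldehyde, 20 diethyl [(2E)-3-cyano-2-methylprop-2-en-1-yl]phosphonate
Product: 21 (2E,4E,6S)-3,9-dimethyl-6-{2-[(triethylsilyl)oxy]propan-2-yl}deca-2,4,8-trienenitrile
Conditions: 20 (1.3 equiv), LiN(SiMe3)2, THF, −78 to 0 °C
Reagents that add atoms: none
Why: Vinylogous Horner–Wadsworth–Emmons olefination should form the (E)-C3'=C4' bond and carry in C4'–C7'; the minor (2Z) isomer is removed by chromatography.

Step 12
Reactants: 21 nitrile
Product: 22 (2E,4E,6S)-3,9-dimethyl-6-{2-[(triethylsilyl)oxy]propan-2-yl}deca-2,4,8-trienal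
Conditions: iBu2AlH (1.2 equiv), toluene, −78 °C; wet SiO2
Reagents that add atoms: water, O
Why: Partial reduction of the conjugated nitrile to the aluminium imine and mild hydrolysis should give the dienal without touching the silyl ether or the alkenes.

Step 13
Reactants: 22 dienal, 23 ethyl (2E)-4-(diethoxyphosphoryl)-3-methylbut-2-enoate
Product: 24 ethyl (2E,4E,6E,8E,10S)-3,7,13-trimethyl-10-{2-[(triethylsilyl)oxy]propan-2-yl}tetradeca-2,4,6,8,12-pentaenoate
Conditions: 23 (1.3 equiv), LiN(SiMe3)2, THF, −78 to 0 °C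
Reagents that add atoms: none
Why: A second vinylogous Horner–Wadsworth–Emmons olefination, as used for retinoates, should form the (E)-C7'=C8' bond and bring in C8'–C11'.

Step 14
Reactants: 24 pentaenoate
Product: 25 (2E,4E,6E,8E,10S)-3,7,13-trimethyl-10-{2-[(triethylsilyl)oxy]propan-2-yl}tetradeca-2,4,6,8,12-pentaen-1-ol
Conditions: iBu2AlH (2.5 equiv), CH2Cl2, −78 °C; aq. KNaC4H4O6
Reagents that add atoms: none
Why: 1,2-Reduction of the conjugated ester with the aluminium hydride should give the allylic alcohol without conjugate reduction.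

Step 15
Reactants: 25 allylic alcohol
Product: 26 [(2E,4E,6E,8E,10S)-10-(2-hydroxypropan-2-yl)-3,7,13-trimethyltetradeca-2,4,6,8,12-pentaen-1-yl]triphenylphosphonium bromide
Conditions: PPh3·HBr (1.2 equiv), MeOH, rt
Reagents that add atoms: triphenylphosphine hydrobromide, [PH+](c1ccccc1)(c1ccccc1)c1ccccc1.[Br-]
Why: Phosphonium salt formation through the polyenyl cation, as in the retinol to retinylphosphonium conversion; the acidic methanol should also methanolyse the tertiary triethylsilyl ether, while the non-allylic tertiary alcohol does not ionise.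

Step 16
Reactants: 15 polyene aldehyde, 26 phosphonium bromide
Product: 27 ethyl (2E)-4-{(1R,5R)-5-[(1E,3E,5E,7E,9E,11E,13E,15E,17E,19E,21E,23S)-23-(2-hydroxypropan-2-yl)-3,7,12,16,20,26-hexamethylheptacosa-1,3,5,7,9,11,13,15,17,19,21,25-dodecaen-1-yl]-4,6,6-trimethylcyclohex-3-en-1-yl}-2-methylbut-2-enoate
Conditions: NaOEt (2.2 equiv), EtOH/CH2Cl2, rt; then heptane, 80 °C, dark, N2
Reagents that add atoms: none
Why: Wittig union of the two C-rich fragments at C11'=C12', followed by thermal equilibration of the hindered (Z) isomer to the all-(E) chain; the free tertiary hydroxyl only consumes one extra equivalent of base.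

Step 17
Reactants: 27 C50 ethyl ester
Product: 28 CNP0409952.1 (target)
Conditions: iBu2AlH (4 equiv), THF/CH2Cl2, −78 °C; aq. KNaC4H4O6
Reagents that add atoms: none
Why: 1,2-Reduction of the α-methyl enoate should give the (E)-allylic alcohol and leave the polyene, the ring alkene and all three stereocenters unchanged.

**Compound list**

1 | (S)-α-ionone, (3E)-4-[(1S)-2,6,6-trimethylcyclohex-2-en-1-yl]but-3-en-2-one | CC(=O)/C=C/[C@@H]1C(C)=CCCC1(C)C | starting material
2 | 2-methyl-2-{(E)-2-[(1S)-2,6,6-trimethylcyclohex-2-en-1-yl]ethenyl}-1,3-dioxolane | CC1(OCCO1)/C=C/[C@@H]2C(C)=CCCC2(C)C | intermediate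
3 | (5S)-4,4-dimethyl-5-[(E)-2-(2-methyl-1,3-dioxolan-2-yl)ethenyl]-6-oxoheptanal | CC1(OCCO1)/C=C/[C@H](C(C)=O)C(C)(C)CCC=O | intermediate
4 | (R)-2-(methoxydiphenylmethyl)pyrrolidine | COC(c1ccccc1)(c1ccccc1)[C@H]1CCCN1 | starting material
5 | vinyltriphenylphosphonium bromide | C=C[P+](c1ccccc1)(c1ccccc1)c1ccccc1.[Br-] | starting material
6 | (E)-enamine of aldehyde 3 with amine 4 (C6 as in 3) | CC1(OCCO1)/C=C/[C@H](C(C)=O)C(C)(C)C/C=C/N2CCC[C@@H]2C(OC)(c3ccccc3)c3ccccc3 | intermediate
7 | phosphorus ylide from C2-alkylation of 6 (C2–C3 formed, ylide carbon C4) | CC1(OCCO1)/C=C/[C@H](C(C)=O)C(C)(C)[C@H](CC=P(c2ccccc2)(c2ccccc2)c2ccccc2)/C=C/N2CCC[C@@H]2C(OC)(c3ccccc3)c3ccccc3 | intermediate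
8 | ring enamine (cyclohexene closed, C2'' still the enamine, dioxolane in place) | CC1(OCCO1)/C=C/[C@@H]2C(C)=CC[C@H](/C=C/N3CCC[C@@H]3C(OC)(c4ccccc4)c4ccccc4)C2(C)C | intermediate
9 | (3E)-4-[(1R,5R)-2,6,6-trimethyl-5-(2-oxoethyl)cyclohex-2-en-1-yl]but-3-en-2-one | CC(=O)/C=C/[C@@H]1C(C)=CC[C@H](CC=O)C1(C)C | intermediate
10 | ethyl 2-(triphenyl-λ5-phosphanylidene)propanoate | CCOC(=O)C(C)=P(c1ccccc1)(c1ccccc1)c1ccccc1 | starting material
11 | ethyl (2E)-2-methyl-4-{(1R,5R)-4,6,6-trimethyl-5-[(1E)-3-oxobut-1-en-1-yl]cyclohex-3-en-1-yl}but-2-enoate | CC(=O)/C=C/[C@@H]1C(C)=CC[C@H](C/C=C(\C)C(=O)OCC)C1(C)C | intermediate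
12 | ethyl (2E)-4-{(1R,5R)-5-[(1E)-3-hydroxy-3-methylpenta-1,4-dien-1-yl]-4,6,6-trimethylcyclohex-3-en-1-yl}-2-methylbut-2-enoate (carbinol epimers) | C=CC(C)(O)/C=C/[C@@H]1C(C)=CC[C@H](C/C=C(\C)C(=O)OCC)C1(C)C | intermediate
13 | {(2E,4E)-5-[(1R,5R)-5-[(2E)-4-ethoxy-3-methyl-4-oxobut-2-en-1-yl]-2,6,6-trimethylcyclohex-2-en-1-yl]-3-methylpenta-2,4-dien-1-yl}triphenylphosphonium bromide | C(/C=C(C)/C=C/[C@@H]1C(C)=CC[C@H](C/C=C(\C)C(=O)OCC)C1(C)C)[P+](c1ccccc1)(c1ccccc1)c1ccccc1.[Br-] | intermediate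
14 | (2E,4E,6E)-2,7-dimethylocta-2,4,6-trienedial | O=C/C(C)=C/C=C/C=C(\C)C=O | starting material
15 | ethyl (2E)-4-{(1R,5R)-5-[(1E,3E,5E,7E,9E,11E)-3,7,12-trimethyl-13-oxotrideca-1,3,5,7,9,11-hexaen-1-yl]-4,6,6-trimethylcyclohex-3-en-1-yl}-2-methylbut-2-enoate | O=C/C(C)=C/C=C/C=C(C)/C=C/C=C(C)/C=C/[C@@H]1C(C)=CC[C@H](C/C=C(\C)C(=O)OCC)C1(C)C | intermediate
16 | (R)-lavandulol, (2R)-5-methyl-2-(prop-1-en-2-yl)hex-4-en-1-ol | CC(C)=CC[C@@H](CO)C(C)=C | starting material
17 | (2S)-2-(2-hydroxypropan-2-yl)-5-methylhex-4-en-1-ol | CC(C)=CC[C@@H](CO)C(C)(C)O | intermediate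
18 | triethyl{[(2S)-5-methyl-2-{2-[(triethylsilyl)oxy]propan-2-yl}hex-4-en-1-yl]oxy}silane | CC(C)=CC[C@@H](CO[Si](CC)(CC)CC)C(C)(C)O[Si](CC)(CC)CC | intermediate
19 | (2R)-5-methyl-2-{2-[(triethylsilyl)oxy]propan-2-yl}hex-4-enal | CC(C)=CC[C@@H](C=O)C(C)(C)O[Si](CC)(CC)CC | intermediate
20 | diethyl [(2E)-3-cyano-2-methylprop-2-en-1-yl]phosphonate | CCOP(=O)(OCC)C/C(C)=C/C#N | starting material
21 | (2E,4E,6S)-3,9-dimethyl-6-{2-[(triethylsilyl)oxy]propan-2-yl}deca-2,4,8-trienenitrile | CC(C)=CC[C@@H](/C=C/C(C)=C/C#N)C(C)(C)O[Si](CC)(CC)CC | intermediate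
22 | (2E,4E,6S)-3,9-dimethyl-6-{2-[(triethylsilyl)oxy]propan-2-yl}deca-2,4,8-trienal | CC(C)=CC[C@@H](/C=C/C(C)=C/C=O)C(C)(C)O[Si](CC)(CC)CC | intermediate
23 | ethyl (2E)-4-(diethoxyphosphoryl)-3-methylbut-2-enoate | CCOC(=O)/C=C(\C)CP(=O)(OCC)OCC | starting material
24 | ethyl (2E,4E,6E,8E,10S)-3,7,13-trimethyl-10-{2-[(triethylsilyl)oxy]propan-2-yl}tetradeca-2,4,6,8,12-pentaenoate | CC(C)=CC[C@@H](/C=C/C(C)=C/C=C/C(C)=C/C(=O)OCC)C(C)(C)O[Si](CC)(CC)CC | intermediate
25 | (2E,4E,6E,8E,10S)-3,7,13-trimethyl-10-{2-[(triethylsilyl)oxy]propan-2-yl}tetradeca-2,4,6,8,12-pentaen-1-ol | CC(C)=CC[C@@H](/C=C/C(C)=C/C=C/C(C)=C/CO)C(C)(C)O[Si](CC)(CC)CC | intermediate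
26 | [(2E,4E,6E,8E,10S)-10-(2-hydroxypropan-2-yl)-3,7,13-trimethyltetradeca-2,4,6,8,12-pentaen-1-yl]triphenylphosphonium bromide | CC(C)=CC[C@@H](/C=C/C(C)=C/C=C/C(C)=C/C[P+](c1ccccc1)(c1ccccc1)c1ccccc1)C(C)(C)O.[Br-] | intermediate
27 | ethyl (2E)-4-{(1R,5R)-5-[(1E,3E,5E,7E,9E,11E,13E,15E,17E,19E,21E,23S)-23-(2-hydroxypropan-2-yl)-3,7,12,16,20,26-hexamethylheptacosa-1,3,5,7,9,11,13,15,17,19,21,25-dodecaen-1-yl]-4,6,6-trimethylcyclohex-3-en-1-yl}-2-methylbut-2-enoate | CC(C)=CC[C@@H](/C=C/C(C)=C/C=C/C(C)=C/C=C/C(C)=C/C=C/C=C(C)/C=C/C=C(C)/C=C/[C@@H]1C(C)=CC[C@H](C/C=C(\C)C(=O)OCC)C1(C)C)C(C)(C)O | intermediate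
28 | CNP0409952.1, (2E)-4-{(1R,5R)-5-[(1E,3E,5E,7E,9E,11E,13E,15E,17E,19E,21E,23S)-23-(2-hydroxypropan-2-yl)-3,7,12,16,20,26-hexamethylheptacosa-1,3,5,7,9,11,13,15,17,19,21,25-dodecaen-1-yl]-4,6,6-trimethylcyclohex-3-en-1-yl}-2-methylbut-2-en-1-ol | CC(C)=CC[C@@H](/C=C/C(C)=C/C=C/C(C)=C/C=C/C(C)=C/C=C/C=C(C)/C=C/C=C(C)/C=C/[C@@H]1C(C)=CC[C@H](C/C=C(\C)CO)C1(C)C)C(C)(C)O | target

**Step count and risks**

Total step count: 17. Longest linear sequence: 10 steps (steps 8–15, then 16 and 17, from 16). The ring-end branch is 9 steps (steps 1–7, then 16 and 17).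

Steps most likely to fail:

1. Step 3 (the labelled step). Ylide 7 may be protonated before it cyclises, enamine 6 may be alkylated at its α-carbon by the two-electron Michael pathway, or the amine may give poor facial control at C2. The fallback makes the two bonds separately by known reactions; it sets out from 3 and comes back at 11. Organocatalytic α-selenenylation (N-(phenylseleno)phthalimide, cat. pyrrolidine) and NaIO4 oxidation with syn-elimination should give (2E,5S)-4,4-dimethyl-5-[(E)-2-(2-methyl-1,3-dioxolan-2-yl)ethenyl]-6-oxohept-2-enal F1. An imidazolidinone-catalysed Mukaiyama–Michael addition of 1-(tert-butyldimethylsilyloxy)-1-(propan-2-ylsulfanyl)ethene (catalyst enantiomer chosen for Re-face attack at C2) should set C2 and give S-propan-2-yl (3S,5S)-4,4-dimethyl-5-[(E)-2-(2-methyl-1,3-dioxolan-2-yl)ethenyl]-6-oxo-3-(2-oxoethyl)heptanethioate F2. Wittig reaction with 10 should give S-propan-2-yl (3S,5S)-3-[(2E)-4-ethoxy-3-methyl-4-oxobut-2-en-1-yl]-4,4-dimethyl-5-[(E)-2-(2-methyl-1,3-dioxolan-2-yl)ethenyl]-6-oxoheptanethioate F3. Fukuyama reduction (Et3SiH, Pd/C, acetone) should give ethyl (2E,5S,7S)-2,6,6-trimethyl-7-[(E)-2-(2-methyl-1,3-dioxolan-2-yl)ethenyl]-8-oxo-5-(2-oxoethyl)non-2-enoate F4. Intramolecular McMurry coupling of its aldehyde with the methyl ketone (TiCl3(DME)1.5, Zn–Cu couple, DME, reflux, high dilution) should close C4=C5 and give ethyl (2E)-2-methyl-4-{(1R,5R)-4,6,6-trimethyl-5-[(E)-2-(2-methyl-1,3-dioxolan-2-yl)ethenyl]cyclohex-3-en-1-yl}but-2-enoate F5. PPTS in wet acetone then removes the dioxolane and returns to 11.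

2. Step 2. Ozone may also cleave the C7=C8 alkene, and the keto aldehyde may epimerise at C6 or close by aldol reaction during work-up. The fallback goes from 2 to 3: osmylation (OsO4 cat., NMO, acetone/H2O), which is more sensitive to the steric shielding of C7=C8, should give (6S)-1,5,5-trimethyl-6-[(E)-2-(2-methyl-1,3-dioxolan-2-yl)ethenyl]cyclohexane-1,2-diol F6 (cis-diol, both faces), and neutral glycol cleavage (NaIO4, THF/H2O, pH 7) returns to 3.

3. Step 11. The basic conditions may epimerise the α-branched aldehyde 19 at C2' or eliminate its β-silyloxy group. The fallback goes from 19 to 21: a base-free Wittig reaction with 1-(triphenyl-λ5-phosphanylidene)propan-2-one (toluene, 60 °C) should give (3E,5S)-8-methyl-5-{2-[(triethylsilyl)oxy]propan-2-yl}nona-3,7-dien-2-one F7, whose methyl ketone is then olefinated with diethyl (cyanomethyl)phosphonate (NaH, THF) to return to 21 after removal of the (2Z) isomer.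

Further compounds
F1 | step 3 | (2E,5S)-4,4-dimethyl-5-[(E)-2-(2-methyl-1,3-dioxolan-2-yl)ethenyl]-6-oxohept-2-enal | CC1(OCCO1)/C=C/[C@H](C(C)=O)C(C)(C)/C=C/C=O
F2 | step 3 | S-propan-2-yl (3S,5S)-4,4-dimethyl-5-[(E)-2-(2-methyl-1,3-dioxolan-2-yl)ethenyl]-6-oxo-3-(2-oxoethyl)heptanethioate | CC1(OCCO1)/C=C/[C@H](C(C)=O)C(C)(C)[C@H](CC(=O)SC(C)C)CC=O
F3 | step 3 | S-propan-2-yl (3S,5S)-3-[(2E)-4-ethoxy-3-methyl-4-oxobut-2-en-1-yl]-4,4-dimethyl-5-[(E)-2-(2-methyl-1,3-dioxolan-2-yl)ethenyl]-6-oxoheptanethioate | CC1(OCCO1)/C=C/[C@H](C(C)=O)C(C)(C)[C@H](CC(=O)SC(C)C)C/C=C(\C)C(=O)OCC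
F4 | step 3 | ethyl (2E,5S,7S)-2,6,6-trimethyl-7-[(E)-2-(2-methyl-1,3-dioxolan-2-yl)ethenyl]-8-oxo-5-(2-oxoethyl)non-2-enoate | CC1(OCCO1)/C=C/[C@H](C(C)=O)C(C)(C)[C@H](CC=O)C/C=C(\C)C(=O)OCC
F5 | step 3 | ethyl (2E)-2-methyl-4-{(1R,5R)-4,6,6-trimethyl-5-[(E)-2-(2-methyl-1,3-dioxolan-2-yl)ethenyl]cyclohex-3-en-1-yl}but-2-enoate | CC1(OCCO1)/C=C/[C@@H]2C(C)=CC[C@H](C/C=C(\C)C(=O)OCC)C2(C)C
F6 | step 2 | (6S)-1,5,5-trimethyl-6-[(E)-2-(2-methyl-1,3-dioxolan-2-yl)ethenyl]cyclohexane-1,2-diol (cis-diol, both faces) | CC1(OCCO1)/C=C/[C@@H]2C(C)(O)C(O)CCC2(C)C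
F7 | step 11 | (3E,5S)-8-methyl-5-{2-[(triethylsilyl)oxy]propan-2-yl}nona-3,7-dien-2-one | CC(C)=CC[C@@H](/C=C/C(C)=O)C(C)(C)O[Si](CC)(CC)CC
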